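**Strategy.** The target, polypoda-7,13,17,21-tetraene, is cut at C11–C12 into farnesyl bromide and a drimenyl nucleophile, and the drimane core is traced to (R)-carvone. Carvone supplies ring B with the C7=C8 methyl alkene, the C5 stereocentre and, as its isopropenyl group, the latent gem-dimethyl carbon C4 of ring A. After two stereoselective α′-alkylations (C10 methyl, then a 3-iodopropyl arm, C1–C3), the key step unites two electrophilic carbons: metal-hydride hydrogen-atom transfer turns the isopropenyl group into the tertiary C4 radical, which nickel couples with the C3 iodide. One operation thus forges C3–C4, the quaternary C4 and the trans-fused ring A (C1–C5, C10).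

Key step: step 3

Remark on the chemistry: drimane numbering is used throughout. Ring A is C1, C2, C3, C4, C5, C10; ring B is C5 to C10; C11 is the CH2 group on C9 and C12 the first carbon of the farnesyl unit. LiN(iPr)2 is taken as the commercial solution.

Step 1
Reactants: 1 (R)-carvone; 2 iodomethane
Product: 3 (5R)-2,6-dimethyl-5-(prop-1-en-2-yl)cyclohex-2-en-1-one (6-methylcarvone, both C6 epimers)
Conditions: LiN(iPr)2 (1.1 equiv), THF, −78 °C; then MeI, −78 → 0 °C
Reagents that add atoms: iodomethane, CI
Why: Kinetic deprotonation gives the cross-conjugated α′-enolate, whose C-methylation is a standard enolate alkylation; the new C6 centre need not be controlled because step 2 planarises it again.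

Step 2
Reactants: 3 6-methylcarvone; 4 1,3-diiodopropane
Product: 5 (5S,6S)-6-(3-iodopropyl)-2,6-dimethyl-5-(prop-1-en-2-yl)cyclohex-2-en-1-one
Conditions: LiN(iPr)2 (1.1 equiv), THF, −78 °C; then DMPU and 1,3-diiodopropane (4 equiv), −78 → 0 °C
Reagents that add atoms: 1,3-diiodopropane, ICCCI
Why: Enolate alkylation (SN2) of the tetrasubstituted α′-enolate should occur anti to the neighbouring isopropenyl group, which sets the quaternary C10 with the iodopropyl arm trans and the methyl group cis to the isopropenyl group, as a trans ring fusion requires.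

Step 3
Reactants: 5 (5S,6S)-6-(3-iodopropyl)-2,6-dimethyl-5-(prop-1-en-2-yl)cyclohex-2-en-1-one
Product: 6 (4aS,8aS)-2,5,5,8a-tetramethyl-4a,5,6,7,8,8a-hexahydronaphthalen-1(4H)-one (11-nordrim-7-en-9-one)
Conditions: Mn(dpm)3 (20 mol %; dpm = 2,2,6,6-tetramethylheptane-3,5-dionate), Ni(acac)2 (10 mol %), PhSiH3 (2 equiv), K2CO3 (1.5 equiv), (CF3)2CHOH/1,2-dichloroethane, rt, 0.01 M
Reagents that add atoms: none
Why: Proposed new method: PhSiH3 should turn Mn(dpm)3 into a manganese hydride that delivers a hydrogen atom to the terminal CH2 of the isopropenyl group (Markovnikov) and leaves the tertiary C4 radical, while low-valent nickel inserts into the C3–I bond, captures that radical and closes the C3–C4 bond by C(sp3)–C(sp3) reductive elimination. The closest known reaction type is the intermolecular Mn/Ni dual-catalytic Markovnikov hydroalkylation of unactivated 1,1-disubstituted olefins with primary alkyl iodides, which gives quaternary carbons; here it would run within one molecule and join two carbons that are both electrophilic. Ring A (C1, C2, C3, C4, C5, C10) closes as a six-membered carbocycle through a seven-membered alkylnickel metallacycle, and ring B is already in place from carvone. No new stereocentre forms, since C4 carries two methyl groups; the trans ring fusion follows from the trans C5 and C10 arms set in step 2, which can reach each other only from a diequatorial chair that becomes the trans-decalin. The step needs hydrogen-atom transfer to the electron-rich 1,1-disubstituted olefin in preference to the electron-poor C7=C8 enone, as is usual in metal-hydride hydrofunctionalisations of carvone, and ring closure in preference to plain reduction of either terminus, which the proximity of C3 and C4 and high dilution should favour.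

Step 4
Reactants: 6 11-nordrim-7-en-9-one; 7 methyltriphenylphosphonium bromide
Product: 8 (4aS,8aS)-2,5,5,8a-tetramethyl-1-methylidene-1,4,4a,5,6,7,8,8a-octahydronaphthalene (drima-7,9(11)-diene)
Conditions: Ph3PCH3Br (3 equiv), KOtBu (2.8 equiv), toluene, 90 °C
Reagents that add atoms: methyltriphenylphosphonium bromide, C[P+](c1ccccc1)(c1ccccc1)c1ccccc1.[Br-]
Why: Wittig methylenation with an excess of the ylide at elevated temperature is the usual answer to hindered ketones; the carbonyl group cannot enolise toward C10, and no stereocentre is touched.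

Step 5
Reactants: 8 drima-7,9(11)-diene
Product: 10 drimenol, via alkylborane 9 (not isolated)
Conditions: 9-BBN dimer, THF, 0 °C → rt; then aqueous NaOH, H2O2, 0 °C
Reagents that add atoms: hydrogen peroxide, OO
Why: Hydroboration–oxidation with 9-BBN should place boron on the terminal C11 of the exocyclic olefin and spare the trisubstituted C7=C8 bond; syn addition from the α face, anti to the axial C10 methyl group, puts the new C9 hydrogen α and C11 β (equatorial), and the C–B bond is oxidised with retention.

Step 6
Reactants: 10 drimenol
Product: 11 (1S,4aS,8aS)-1-(iodomethyl)-2,5,5,8a-tetramethyl-1,4,4a,5,6,7,8,8a-octahydronaphthalene (drimenyl iodide)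
Conditions: PPh3, imidazole, I2, CH2Cl2, 0 °C → rt
Reagents that add atoms: iodine, II
Why: Appel-type iodination converts the primary alcohol into the iodide by SN2 at C11, which is not a stereocentre, so C9 is untouched.

Step 7
Reactants: 11 drimenyl iodide; 12 (2E,6E)-farnesyl bromide
Product: 14 polypoda-7,13,17,21-tetraene, via drimenylmagnesium iodide 13 (not isolated)
Conditions: Mg turnings (activated), THF, rt → 40 °C; then 12, Li2CuCl4 (3 mol %), THF, −78 → 0 °C
Reagents that add atoms: (2E,6E)-farnesyl bromide, CC(C)=CCC/C(C)=C/CC/C(C)=C/CBr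
Why: Magnesium insertion gives the primary homoallylic Grignard reagent, and the Li2CuCl4-catalysed (Kochi-type) coupling with the primary allylic bromide should proceed at the α-carbon with retention of the E geometry, which forms C11–C12 without touching a stereocentre.

**Compound list**

1 | (R)-carvone, (5R)-2-methyl-5-(prop-1-en-2-yl)cyclohex-2-en-1-one | O=C1C(C)=CC[C@@H](C(C)=C)C1 | starting material
2 | iodomethane | CI | starting material
3 | (5R)-2,6-dimethyl-5-(prop-1-en-2-yl)cyclohex-2-en-1-one (6-methylcarvone, both C6 epimers) | O=C1C(C)=CC[C@@H](C(C)=C)C1C | intermediate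
4 | 1,3-diiodopropane | ICCCI | starting material
5 | (5S,6S)-6-(3-iodopropyl)-2,6-dimethyl-5-(prop-1-en-2-yl)cyclohex-2-en-1-one | O=C1C(C)=CC[C@@H](C(C)=C)[C@]1(C)CCCI | intermediate
6 | (4aS,8aS)-2,5,5,8a-tetramethyl-4a,5,6,7,8,8a-hexahydronaphthalen-1(4H)-one (11-nordrim-7-en-9-one) | O=C1C(C)=CC[C@H]2C(C)(C)CCC[C@]12C | intermediate
7 | methyltriphenylphosphonium bromide | C[P+](c1ccccc1)(c1ccccc1)c1ccccc1.[Br-] | starting material
8 | (4aS,8aS)-2,5,5,8a-tetramethyl-1-methylidene-1,4,4a,5,6,7,8,8a-octahydronaphthalene (drima-7,9(11)-diene) | C=C1C(C)=CC[C@H]2C(C)(C)CCC[C@]12C | intermediate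
9 | B-(drim-7-en-11-yl)-9-borabicyclo[3.3.1]nonane (alkylborane) | C([C@H]1C(C)=CC[C@H]2C(C)(C)CCC[C@]12C)B1C2CCCC1CCC2 | intermediate (not isolated)
10 | drimenol, [(1S,4aS,8aS)-2,5,5,8a-tetramethyl-1,4,4a,5,6,7,8,8a-octahydronaphthalen-1-yl]methanol | OC[C@H]1C(C)=CC[C@H]2C(C)(C)CCC[C@]12C | intermediate
11 | (1S,4aS,8aS)-1-(iodomethyl)-2,5,5,8a-tetramethyl-1,4,4a,5,6,7,8,8a-octahydronaphthalene (drimenyl iodide) | IC[C@H]1C(C)=CC[C@H]2C(C)(C)CCC[C@]12C | intermediate
12 | (2E,6E)-farnesyl bromide, (2E,6E)-1-bromo-3,7,11-trimethyldodeca-2,6,10-triene | CC(C)=CCC/C(C)=C/CC/C(C)=C/CBr | starting material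
13 | drim-7-en-11-ylmagnesium iodide (drimenylmagnesium iodide) | I[Mg]C[C@H]1C(C)=CC[C@H]2C(C)(C)CCC[C@]12C | intermediate (not isolated)
14 | polypoda-7,13,17,21-tetraene, (1S,4aS,8aS)-2,5,5,8a-tetramethyl-1-[(3E,7E)-4,8,12-trimethyltrideca-3,7,11-trien-1-yl]-1,4,4a,5,6,7,8,8a-octahydronaphthalene | CC(C)=CCC/C(C)=C/CC/C(C)=C/CC[C@H]1C(C)=CC[C@H]2C(C)(C)CCC[C@]12C | target

**Step count and risks**

Total step count: 7. Longest linear sequence: 7 steps (1 → 14).

Steps most likely to fail:

1. Step 3 (proposed new method). The tertiary radical or the alkylnickel species may be reduced before they meet, which would give the isopropyl compound or the deiodinated compound without C–C bond formation, or the hydride may attack the enone. The fallback closes ring A by an established Giese-type radical cyclisation and sets out from 3. The lithium enolate of 3 (LiN(iPr)2, THF, −78 °C) would be alkylated with ethyl 2-(bromomethyl)acrylate, again anti to the isopropenyl group, to give the acrylate-armed enone F1. Fe(acac)3 and PhSiH3 in EtOH/ethylene glycol at 60 °C would generate the same tertiary C4 radical, which adds in the 6-endo mode to the CH2 terminus of the acrylate (C3) and gives the bicyclic ester F2 as a mixture of C2 epimers. Saponification (LiOH, THF/MeOH/H2O) would give the acid F3. Photocatalytic hydrodecarboxylation (9-mesityl-10-phenylacridinium tetrafluoroborate cat., PhSSPh cat., iPr2NEt, trifluoroethanol, blue light) would then remove the C2 carboxyl group, and the fallback comes back to the route at 6.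

2. Step 7. The hindered Grignard reagent may form sluggishly or undergo Wurtz-type homocoupling, and the copper-catalysed coupling may leak into the branched SN2′ mode or erode the E geometry. The fallback reverses the polarity of the C11–C12 union and sets out from 11 and 12. (2E,6E)-Farnesyl phenyl sulfone F4 would be made from 12 with PhSO2Na (DMF, rt), lithiated (n-BuLi, THF/HMPA, −78 °C) and alkylated with iodide 11 to give the C12 sulfone F5. Hydride displacement of the allylic sulfonyl group (LiBHEt3, PdCl2(dppp) cat., THF, 0 °C) should then proceed without moving the C13=C14 double bond, and the fallback arrives at 14.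

3. Step 4. The α-quaternary, cross-conjugated carbonyl group may resist the ylide, or the basic medium may deprotonate C6 and deconjugate the enone. The fallback brings in C11 as an epoxide carbon and sets out from 6. Dimethylsulfonium methylide (Me3SI, n-BuLi, THF, −10 °C) should add to the C9 carbonyl group from the α face, anti to the axial C10 methyl group, and give the vinyl epoxide F6 with the oxygen on the β face. Palladium-catalysed hydrogenolysis with formate (Pd2(dba)3, PBu3, HCO2H/Et3N, dioxane, rt) would open the allylic C9–O bond with inversion, deliver hydride to C9 from the α face and leave the C7=C8 bond in place. The fallback comes back to the route at 10 and bypasses step 5.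

**Further compounds**

F1 | step 3 | ethyl 2-{[(1S,6S)-1,3-dimethyl-2-oxo-6-(prop-1-en-2-yl)cyclohex-3-en-1-yl]methyl}prop-2-enoate | O=C1C(C)=CC[C@@H](C(C)=C)[C@]1(C)CC(=C)C(=O)OCC
F2 | step 3 | ethyl 11-nor-9-oxodrim-7-ene-2-carboxylate (ethyl ester at C2 of 6, both C2 epimers) | O=C1C(C)=CC[C@H]2C(C)(C)CC(C(=O)OCC)C[C@]12C
F3 | step 3 | 11-nor-9-oxodrim-7-ene-2-carboxylic acid (both C2 epimers) | O=C1C(C)=CC[C@H]2C(C)(C)CC(C(=O)O)C[C@]12C
F4 | step 7 | (2E,6E)-farnesyl phenyl sulfone | CC(C)=CCC/C(C)=C/CC/C(C)=C/CS(=O)(=O)c1ccccc1
F5 | step 7 | 12-(phenylsulfonyl)polypoda-7,13,17,21-tetraene (both C12 epimers) | CC(C)=CCC/C(C)=C/CC/C(C)=C/C(S(=O)(=O)c1ccccc1)C[C@H]1C(C)=CC[C@H]2C(C)(C)CCC[C@]12C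
F6 | step 4 | 9,11-epoxydrim-7-ene (spiro-epoxide of 6, oxygen cis to the C10 methyl group) | C1O[C@]12C(C)=CC[C@H]3C(C)(C)CCC[C@]23C
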